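Follow one molecule of electrophile.

| flask | electrophile | nucleophile | free base | remark | time |
|---|---|---|---|---|---|
| Friday's | 0.35 M | 0.275 M | 0.20 M | run made earlier |  |
| Tuesday's | 0.55 M | 0.275 M | 0.20 M | run made earlier |  |
| flask | 0.25 M | 0.275 M | 0.200 M |  | 2.0 h |

- Friday's (time / min: electrophile / %, product / %): 20.0: 19, 47; 40.0: 10, 55; 50.0: 10, 59; 80.0: 8, 62
- Tuesday's (time / min: electrophile / %, product / %): 6.00: 52, 29; 12.0: 31, 33; 30.0: 16, 43; 80.0: 12, 42

(readings scatter by 2 percentage points)

- part of the electrophile that has reacted at 2.0 h
- share of the unused nucleophile that is free and not bound as protonated nucleophile, at 2.0 h

- product is meant together with its crystals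
- solid, in amounts per volume of the solution: crystals
- what may be going on: electrophile + nucleophile <-> acid set free + product; nucleophile + acid set free <-> protonated nucleophile; acid set free + free base <-> salt of the base; electrophile <-> dormant form; crystals <-> product
- what has gone from electrophile into another species counts as reacted, even if it can come back
- the earlier runs do not show how much of nucleophile is bound; that part of a forecast is a guess

At the first fork it has become product or it has not. If it has not, it stands as electrophile or as dormant form, which you count as whatever is neither electrophile nor product. At the last readings, the electrophile is 21.1% of that unconverted part on Friday's run and 20.7% on Tuesday's. So I take 20.9% as the free share, the part of the unconverted charge still standing as electrophile.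

unreacted part = free share × part not product

For the bound from below, this flask has less electrophile than Friday's, the same nucleophile and a longer time, so I grant it at least Friday's 62% product:

reacted ≥ 92.1%

For the bound from above, the last readings hold 0.217 M of product on Friday's and 0.231 M on Tuesday's. Friday's, the nearer charge, gives this flask a yield of 86.8%:

reacted ≤ 97.2%

The forecast says 97% (94% to 98.5%), at the top of my bracket, and 75% (50% to 95%) for the free nucleophile, “which is a guess”.

The flask gives 94.9% and 75.6%, both within the forecast's ranges. Its product of 75.3% with the free share gives 94.8% reacted. In this flask at 2.0 h, the step making product relaxes with a half-life of 0.0523 h, short against the time. The net rate of making dissolved product in this flask is then 0.980 of the net rate at which it passes into crystals, which stand at 11.1%.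

    electrophile + nucleophile ⇌ acid set free + product (K = 0.310, k = 0.370 M⁻¹ min⁻¹)
    nucleophile + acid set free ⇌ protonated nucleophile, settled at all times (K = 1600 M⁻¹)
    acid set free + free base ⇌ salt of the base, settled at all times (K = 25000 M⁻¹)
    electrophile ⇌ dormant form (K = 2.90, k = 0.0590 min⁻¹)
    crystals ⇌ product, rate k5*(cs5 - [product]) while solid is left; crystals form when [product] > cs5 (solubility = 0.160 M, k = 0.530 min⁻¹)

In the neighbour flask with 0.34 M of free base, product of 77.2% and the free share give 95.2% reacted. The computed result is 95.5%.

(All runs were generated by integration for substances that don't exist, and the scatter is random.)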